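**Retrosynthetic overview**
- Target 11 ⇐ tri-MOM (R)-allylic alcohol 10 ⇐ (R)-allylic acetate 9, by acetate methanolysis and then MOM cleavage.
- The C6–CH2 bond and the (R)-carbinol centre of 9 ⇐ 6-iodo-tri-O-MOM-genistein 7 + isoprene 8 + acetate, in one new Pd-catalysed enantioselective, branch-selective aryl-acetoxylation of isoprene.
- 7 ⇐ genistein 4, through the 7,4'-di-MOM ether 5 and 5-OH-directed iodination at C6 (6).
- Genistein 4 ⇐ phloroglucinol 1 + 4-hydroxyphenylacetic acid 2 + one carbon from DMF. The A and B rings are bought; the pyranone C ring is the only ring formed.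

Assumption: the target stereocentre is (R) (OH > isopropenyl > CH2Ar > H). The sense of induction of the new step 5 cannot be predicted with certainty, so the ligand antipode that gives (R)-9 is the one used.

**Step 1**
Reactants: 1 phloroglucinol; 2 4-hydroxyphenylacetic acid
Product: 4 genistein, via deoxybenzoin 3 (not isolated)
Conditions: BF3·OEt2 (solvent), 85 °C; then DMF, MsCl, 70 °C; aq NaOAc work-up
Reagents that add atoms: N,N-dimethylformamide, CN(C)C=O
Why: Friedel–Crafts (Hoesch-type) C-acylation of symmetric phloroglucinol gives deoxybenzoin 3, whose active methylene is formylated by the DMF/MsCl Vilsmeier-type reagent and closed by an ortho-OH with loss of Me2NH (deoxybenzoin isoflavone synthesis); the symmetry of 3 allows only one isoflavone.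

**Step 2**
Reactants: 4 genistein
Product: 5 5-hydroxy-7-(methoxymethoxy)-3-[4-(methoxymethoxy)phenyl]-4H-chromen-4-one
Conditions: MOMCl (2.2 equiv), K2CO3, acetone, 0 °C to rt
Reagents that add atoms: chloromethyl methyl ether, COCCl
Why: Williamson-type O-alkylation of the two acidic, unhindered phenols (7-OH, 4'-OH), while the 5-OH stays locked in its hydrogen bond to C4=O and is not alkylated under these conditions.

**Step 3**
Reactants: 5 7,4'-di-O-MOM-genistein
Product: 6 5-hydroxy-6-iodo-7-(methoxymethoxy)-3-[4-(methoxymethoxy)phenyl]-4H-chromen-4-one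
Conditions: BnMe3N·ICl2 (1.05 equiv), CaCO3, CH2Cl2–MeOH, rt, dark
Reagents that add atoms: benzyltrimethylammonium dichloroiodate, C[N+](C)(C)Cc1ccccc1.Cl[I-]Cl
Why: Electrophilic aromatic iodination directed ortho (C6) by the free chelated 5-OH; the B-ring aryl ether is far less activated, and CaCO3 buffers the HCl so the MOM ethers survive.

**Step 4**
Reactants: 6 6-iodo-7,4'-di-O-MOM-genistein
Product: 7 6-iodo-5,7-bis(methoxymethoxy)-3-[4-(methoxymethoxy)phenyl]-4H-chromen-4-one
Conditions: NaH, MOMCl, DMF, 0 °C to rt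
Reagents that add atoms: chloromethyl methyl ether, COCCl
Why: NaH breaks the 5-OH···O=C hydrogen bond and the small, reactive MOMCl alkylates the hindered phenoxide (Williamson etherification), which removes the only nucleophile that could later cyclise onto the side chain.

**Step 5**
Reactants: 7 6-iodo-5,7,4'-tri-O-MOM-genistein; 8 isoprene
Product: 9 (2R)-1-{5,7-bis(methoxymethoxy)-3-[4-(methoxymethoxy)phenyl]-4-oxo-4H-chromen-6-yl}-3-methylbut-3-en-2-yl acetate
Conditions: Pd2(dba)3 (2.5 mol%), (R,R)-QuinoxP* (6 mol%), CsOAc (2 equiv), isoprene (5 equiv), 4 Å MS, THF, 50 °C, sealed tube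
Reagents that add atoms: cesium acetate, CC(=O)[O-].[Cs+]
Why: Proposed new method: an intermolecular, enantio- and branch-selective three-component aryl-acetoxylation of isoprene, in which oxidative addition of C6–I to Pd(0)/bisphosphine and I→OAc exchange (CsI precipitates) are followed by Heck-type insertion of the less substituted C3=C4 bond of isoprene with aryl going to the terminal CH2, giving the 2-methyl-π-allyl-Pd species ArCH2–CH–C(Me)–CH2 that equilibrates between its faces by π–σ–π through the CH2 terminus, after which the Pd-bound acetate is delivered inner-sphere through a seven-membered 3,3'-type reductive elimination from the η1-allyl isomer (Pd on CH2) to the internal carbon, so the chiral pocket sets the (R) centre and the branched regiochemistry under Curtin–Hammett control, while the acid-free carboxylate and bidentate ligand suppress isoprene telomerisation; the closest known reactions are Larock-type Pd diene heteroannulation with o-iodophenols and Heck/Tsuji–Trost three-component diene carboamination, with inner-sphere branched C–O formation as in Pd allylic C–H esterification.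

**Step 6**
Reactants: 9 tri-MOM (R)-allylic acetate
Product: 10 6-[(2R)-2-hydroxy-3-methylbut-3-en-1-yl]-5,7-bis(methoxymethoxy)-3-[4-(methoxymethoxy)phenyl]-4H-chromen-4-one
Conditions: K2CO3 (0.2 equiv), MeOH, 0 °C to rt
Reagents that add atoms: none
Why: Zemplén-type transesterification cleaves the secondary acetate at the acyl carbon, so the C–O bond at the stereocentre is untouched and (R) is retained; MOM ethers and the alkene are inert.

**Step 7**
Reactants: 10 tri-MOM (R)-allylic alcohol
Product: 11 5,7-dihydroxy-6-[(2R)-2-hydroxy-3-methylbut-3-en-1-yl]-3-(4-hydroxyphenyl)-4H-chromen-4-one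
Conditions: 1.25 M HCl in MeOH, 35–40 °C
Reagents that add atoms: none
Why: Acid-catalysed acetal exchange transfers the three aryl MOM groups to methanol; under these mild conditions the carbinol C–O bond is not ionised, so the (R) centre is retained.

**Compound list**
1 | phloroglucinol (benzene-1,3,5-triol) | Oc1cc(O)cc(O)c1 | starting material
2 | 4-hydroxyphenylacetic acid | OC(=O)Cc1ccc(O)cc1 | starting material
3 | deoxybenzoin, 2-(4-hydroxyphenyl)-1-(2,4,6-trihydroxyphenyl)ethan-1-one (not isolated) | O=C(Cc1ccc(O)cc1)c1c(O)cc(O)cc1O | intermediate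
4 | genistein, 5,7-dihydroxy-3-(4-hydroxyphenyl)-4H-chromen-4-one | O=c1c(-c2ccc(O)cc2)coc2cc(O)cc(O)c12 | intermediate
5 | 5-hydroxy-7-(methoxymethoxy)-3-[4-(methoxymethoxy)phenyl]-4H-chromen-4-one | O=c1c(-c2ccc(OCOC)cc2)coc2cc(OCOC)cc(O)c12 | intermediate
6 | 5-hydroxy-6-iodo-7-(methoxymethoxy)-3-[4-(methoxymethoxy)phenyl]-4H-chromen-4-one | O=c1c(-c2ccc(OCOC)cc2)coc2cc(OCOC)c(I)c(O)c12 | intermediate
7 | 6-iodo-5,7-bis(methoxymethoxy)-3-[4-(methoxymethoxy)phenyl]-4H-chromen-4-one | O=c1c(-c2ccc(OCOC)cc2)coc2cc(OCOC)c(I)c(OCOC)c12 | intermediate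
8 | isoprene (2-methylbuta-1,3-diene) | C=CC(C)=C | starting material
9 | (2R)-1-{5,7-bis(methoxymethoxy)-3-[4-(methoxymethoxy)phenyl]-4-oxo-4H-chromen-6-yl}-3-methylbut-3-en-2-yl acetate | C=C(C)[C@H](OC(C)=O)Cc1c(OCOC)cc2occ(-c3ccc(OCOC)cc3)c(=O)c2c1OCOC | intermediate
10 | 6-[(2R)-2-hydroxy-3-methylbut-3-en-1-yl]-5,7-bis(methoxymethoxy)-3-[4-(methoxymethoxy)phenyl]-4H-chromen-4-one | C=C(C)[C@H](O)Cc1c(OCOC)cc2occ(-c3ccc(OCOC)cc3)c(=O)c2c1OCOC | intermediate
11 | 5,7-dihydroxy-6-[(2R)-2-hydroxy-3-methylbut-3-en-1-yl]-3-(4-hydroxyphenyl)-4H-chromen-4-one (CNP0262941.2) | C=C(C)[C@H](O)Cc1c(O)cc2occ(-c3ccc(O)cc3)c(=O)c2c1O | target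

**Total step count:** 7
**Longest linear sequence:** 7 steps (1/2 → 11)

**Three steps most likely to fail**

Step 5 (the proposed new step). The risks are β-hydride elimination of the π-allyl to the aryl diene, acetate attack at the CH2 terminus (linear acetate), insertion at the substituted end of isoprene, Pd(0) re-ionisation of the product, and insufficient ee. The fallback uses known chemistry only, sets out from 7 and comes back at 10. Stille coupling of 7 with tributyl(3-methylbut-2-en-1-yl)stannane (Pd(PPh3)4, DMF, 90 °C) gives the 6-prenyl tri-MOM isoflavone F5. Shi epoxidation with the D-fructose-derived ketone (Oxone, pH 10.5 buffer, MeCN–DMM–H2O, 0 °C) reacts only at the electron-rich trisubstituted alkene and gives the (R)-epoxide F6. Aluminium isopropoxide in refluxing toluene then removes a methyl proton and opens the epoxide to the isopropenyl carbinol with the C–O stereocentre retained, which is 10.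

Step 3 (C6 versus C8 iodination). If the regioselectivity is poor or di-iodination intervenes, the C6 substituent is introduced by a sigmatropic route that cannot reach C8; it sets out from 5 and comes back at 10. O-Allylation of the 5-OH (allyl bromide, K2CO3, DMF, 60 °C) gives the 5-O-allyl ether F1. Thermal aromatic Claisen rearrangement (N,N-diethylaniline, 190 °C) moves the allyl group to C6, the only free ortho position of O-5, giving the 6-allyl-5-hydroxy compound F2. MOMCl/NaH gives the 6-allyl tri-MOM isoflavone F3. Lemieux–Johnson cleavage (OsO4 cat., NaIO4, 2,6-lutidine, dioxane–H2O) gives the arylacetaldehyde F4. Catalytic asymmetric Nozaki–Hiyama–Kishi coupling with 2-bromopropene (CrCl2/NiCl2 cat., chiral sulfonamide ligand antipode giving (R), Mn, Cp2ZrCl2, MeCN) then gives 10.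

Step 7 (acidic MOM removal next to the free allylic alcohol). The risks are protonation of the isopropenyl group followed by phenol cyclisation to a chroman, semipinacol shift, or methanol addition. The fallback changes the order and the type of cleavage so that the free carbinol never meets acid; it sets out from 9 and comes back at 11. The three MOM ethers of 9 are removed aprotically with ZnBr2/n-PrSH (CH2Cl2, 0 °C, minutes) while the carbinol is still masked as its acetate, giving the triphenol (R)-acetate F7. Mild methanolysis (K2CO3, MeOH, 0 °C to rt, under argon) then releases 11.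

**Further compounds**
F1 | step 3 | 5-(allyloxy)-7-(methoxymethoxy)-3-[4-(methoxymethoxy)phenyl]-4H-chromen-4-one | O=c1c(-c2ccc(OCOC)cc2)coc2cc(OCOC)cc(OCC=C)c12
F2 | step 3 | 6-allyl-5-hydroxy-7-(methoxymethoxy)-3-[4-(methoxymethoxy)phenyl]-4H-chromen-4-one | C=CCc1c(OCOC)cc2occ(-c3ccc(OCOC)cc3)c(=O)c2c1O
F3 | step 3 | 6-allyl-5,7-bis(methoxymethoxy)-3-[4-(methoxymethoxy)phenyl]-4H-chromen-4-one | C=CCc1c(OCOC)cc2occ(-c3ccc(OCOC)cc3)c(=O)c2c1OCOC
F4 | step 3 | 2-{5,7-bis(methoxymethoxy)-3-[4-(methoxymethoxy)phenyl]-4-oxo-4H-chromen-6-yl}acetaldehyde | O=CCc1c(OCOC)cc2occ(-c3ccc(OCOC)cc3)c(=O)c2c1OCOC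
F5 | step 5 | 5,7-bis(methoxymethoxy)-3-[4-(methoxymethoxy)phenyl]-6-(3-methylbut-2-en-1-yl)-4H-chromen-4-one | CC(C)=CCc1c(OCOC)cc2occ(-c3ccc(OCOC)cc3)c(=O)c2c1OCOC
F6 | step 5 | 6-{[(2R)-3,3-dimethyloxiran-2-yl]methyl}-5,7-bis(methoxymethoxy)-3-[4-(methoxymethoxy)phenyl]-4H-chromen-4-one | CC1(C)O[C@@H]1Cc1c(OCOC)cc2occ(-c3ccc(OCOC)cc3)c(=O)c2c1OCOC
F7 | step 7 | (2R)-1-[5,7-dihydroxy-3-(4-hydroxyphenyl)-4-oxo-4H-chromen-6-yl]-3-methylbut-3-en-2-yl acetate | C=C(C)[C@H](OC(C)=O)Cc1c(O)cc2occ(-c3ccc(O)cc3)c(=O)c2c1O
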